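**Retrosynthetic overview**

1. Numbering: ring A is the acyl ring (C1 bears the ester carbonyl, C2 and C3 one methyl each, C4 OH, C5 CHO, C6 OH); ring B is the methyl benzoate ring whose C4 oxygen is acylated.
2. Feature used: the aryl ester hangs on C1 of a resorcinol ring and both partners are di-ortho-substituted, so the ester carbon, C1, C2 and C3 are laid down first in an α-diazo β-keto ester of the ring B phenol (14) and ring A is grown on that ester.
3. Ring A: C5–CHO (last, formylation), then C3–C4, C4–C5, C1–C6 and C1–C2 (Wolff shift, ketene/ynol ether [2+2], four-electron opening, six-electron closure), leading back to 14 and tert-butoxyethyne 21.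
4. 14 comes from ring B phenol 8 and acyl Meldrum's acid 11 (from tigloyl chloride), then diazo transfer; 8 comes from methyl 2,4-dihydroxy-3,6-dimethylbenzoate 1 by C5 methylation and differentiation of the two oxygens; 21 comes from trichloroethene and KOtBu.
5. Ring order: ring B is bought as 1; ring A is the only ring made, in step 11.

Key step: step 11

**Route**

Step 1
Reactants: 1 methyl 2,4-dihydroxy-3,6-dimethylbenzoate
Product: 3 methyl 3-formyl-4,6-dihydroxy-2,5-dimethylbenzoate, via chloro(methoxy)methyl arene 2 (not isolated)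
Conditions: Cl2CHOCH3 (1.5 equiv), TiCl4 (3 equiv), CH2Cl2, −20 to 0 °C; then 1 M aq HCl
Reagents that add atoms: dichloromethyl methyl ether COC(Cl)Cl; water O
Why: Rieche formylation should enter at C5 of ring B, the only unsubstituted ring carbon and one that lies ortho to the 4-OH and para to the 2-OH, and aqueous acid then hydrolyses the α-chloro ether to the aldehyde.

Step 2
Reactants: 3 methyl 3-formyl-4,6-dihydroxy-2,5-dimethylbenzoate
Product: 5 methyl 2,4-dihydroxy-3,5,6-trimethylbenzoate, via hydroxymethyl arene 4 (not isolated)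
Conditions: H2 (3 atm), 10% Pd/C, AcOH, cat. HCl, 40 °C
Reagents that add atoms: none
Why: Catalytic hydrogenation reduces the phenol-activated aryl aldehyde to the benzylic alcohol, which is hydrogenolysed under acid to the methyl group (benzylic C–O hydrogenolysis) while ester and arene should stay intact.

Step 3
Reactants: 5 methyl 2,4-dihydroxy-3,5,6-trimethylbenzoate
Product: 6 methyl 4-(benzyloxy)-2-hydroxy-3,5,6-trimethylbenzoate
Conditions: BnBr (1.05 equiv), K2CO3 (1.1 equiv), acetone, reflux
Reagents that add atoms: benzyl bromide BrCc1ccccc1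
Why: Williamson etherification should take only the 4-OH, because the 2-OH is held in a hydrogen bond to the ester carbonyl and is the less acidic and less nucleophilic of the two.

Step 4
Reactants: 6 methyl 4-(benzyloxy)-2-hydroxy-3,5,6-trimethylbenzoate
Product: 7 methyl 4-(benzyloxy)-2-methoxy-3,5,6-trimethylbenzoate
Conditions: MeI (3 equiv), K2CO3 (2 equiv), DMF, 50 °C
Reagents that add atoms: iodomethane CI
Why: With the reactive phenol capped, the chelated 2-OH is methylated by Williamson etherification under more forcing conditions in a dipolar aprotic solvent.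

Step 5
Reactants: 7 methyl 4-(benzyloxy)-2-methoxy-3,5,6-trimethylbenzoate
Product: 8 methyl 4-hydroxy-2-methoxy-3,5,6-trimethylbenzoate
Conditions: H2 (1 atm), 10% Pd/C, EtOAc, rt
Reagents that add atoms: none
Why: Hydrogenolysis of the benzyl aryl ether frees the C4 phenol of ring B without touching the methyl ether or the ester.

Step 6
Reactants: 9 (E)-2-methylbut-2-enoyl chloride; 10 2,2-dimethyl-1,3-dioxane-4,6-dione
Product: 11 5-[(E)-1-hydroxy-2-methylbut-2-en-1-ylidene]-2,2-dimethyl-1,3-dioxane-4,6-dione
Conditions: pyridine (2.2 equiv), CH2Cl2, 0 °C to rt; cold dilute aq HCl wash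
Reagents that add atoms: none
Why: C-Acylation of Meldrum's acid through the acyl pyridinium ion should give the enolized acyl derivative, the α-methyl group of the tigloyl unit slowing conjugate addition and the weak base limiting deconjugation.

Step 7
Reactants: 11 5-[(E)-1-hydroxy-2-methylbut-2-en-1-ylidene]-2,2-dimethyl-1,3-dioxane-4,6-dione; 8 methyl 4-hydroxy-2-methoxy-3,5,6-trimethylbenzoate
Product: 13 4-(methoxycarbonyl)-3-methoxy-2,5,6-trimethylphenyl (E)-4-methyl-3-oxohex-4-enoate, via acylketene 12 (not isolated)
Conditions: 11 (1.3 equiv), toluene, 110 °C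
Reagents that add atoms: none
Why: Thermal fragmentation of the acyl Meldrum's acid (loss of acetone and CO2) releases an acylketene that adds the phenol O–H, a neutral acylation by a small and very electrophilic ketene that should tolerate the two ortho-methyl groups of 8.

Step 8
Reactants: 13 4-(methoxycarbonyl)-3-methoxy-2,5,6-trimethylphenyl (E)-4-methyl-3-oxohex-4-enoate
Product: 14 4-(methoxycarbonyl)-3-methoxy-2,5,6-trimethylphenyl (E)-2-diazo-4-methyl-3-oxohex-4-enoate
Conditions: 4-acetamidobenzenesulfonyl azide (1.2 equiv), Et3N (1.5 equiv), MeCN, 0 °C to rt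
Reagents that add atoms: 4-acetamidobenzenesulfonyl azide CC(=O)Nc1ccc(cc1)S(=O)(=O)N=[N+]=[N-]
Why: Regitz diazo transfer to the doubly activated methylene of the β-keto ester should proceed under mild amine base, and the sulfonamide is removed by filtration and aqueous wash.

Step 9
Reactants: 15 trichloroethene; 16 potassium tert-butoxide
Product: 18 (E)-1-tert-butoxy-1,2-dichloroethene, via dichloroethyne 17 (not isolated)
Conditions: KOtBu (1.0 equiv), THF, −50 °C to rt
Reagents that add atoms: none
Why: tert-Butoxide eliminates HCl from trichloroethene to dichloroethyne, to which tert-butoxide adds in anti fashion, and protonation of the vinyl anion gives the dichlorovinyl ether (elimination–addition, the established entry to alkynyl ethers).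

Step 10
Reactants: 18 (E)-1-tert-butoxy-1,2-dichloroethene
Product: 21 tert-butoxyethyne, via chloroalkynyl ether 19 (not isolated), via lithium tert-butoxyethynide 20 (not isolated)
Conditions: n-BuLi (2.2 equiv), Et2O, −78 to −40 °C; H2O, −78 °C; bulb-to-bulb transfer below 25 °C under reduced pressure, kept as a cold solution
Reagents that add atoms: none
Why: The first equivalent of n-BuLi effects β-elimination to the chloroalkynyl ether, the second exchanges chlorine for lithium, and cold protonation of the acetylide gives the alkyne, which is never warmed because it fragments to ketene and isobutene.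

Step 11
Reactants: 14 4-(methoxycarbonyl)-3-methoxy-2,5,6-trimethylphenyl (E)-2-diazo-4-methyl-3-oxohex-4-enoate; 21 tert-butoxyethyne
Product: 26 4-(methoxycarbonyl)-3-methoxy-2,5,6-trimethylphenyl 2-tert-butoxy-4-hydroxy-5,6-dimethylbenzoate, via vinylketene 22 (not isolated), via cyclobutenone 23 (not isolated), via dienylketene 24 (not isolated), via cyclohexadienone 25 (not isolated)
Conditions: 21 (3 equiv), degassed CH2Cl2, hν (medium-pressure Hg lamp, Pyrex filter, λ > 300 nm), 15 °C; excess 21 and solvent removed below 20 °C; then toluene, 80 °C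
Reagents that add atoms: none
Why: Light expels N2 from the diazo dicarbonyl and the but-2-en-2-yl group shifts from the ketone carbon to the diazo carbon (Wolff rearrangement, bond C1–C2), giving a ketene whose α-carbon C1 holds the aryloxycarbonyl group and the alkenyl arm. At room temperature the ynol ether should add across the ketene C=C by [2+2] cycloaddition, its unsubstituted nucleophilic carbon bonding to the ketene carbonyl carbon (C4–C5) and its oxygen-bearing carbon to C1 (C1–C6), the polarity-matched sense that sets the tert-butoxy group beside the ester. Warming then breaks C1–C4 of the cyclobutenone by conrotatory four-electron opening, and ring A closes by disrotatory six-electron electrocyclization of the dienylketene between the alkenyl terminus and the ketene carbon (C3–C4), after which the dienone enolizes through the hydrogen on C3 to the C4 phenol. The closest known reaction type is the benzannulation of α,β-unsaturated α-diazo ketones with alkoxy- and siloxyalkynes by way of photochemically generated vinylketenes (Danheiser benzannulation), here with an ester on the ketene carbon. No stereocentre is created in the product, since the quaternary carbon of the cyclobutenone and the sp3 carbon of the dienone are both lost. The step needs carbon and not aryloxy migration in the Wolff shift, which the high migratory aptitude of an alkenyl group on a ketone should secure, and it needs addition to the ketene C=C and not capture through the ester carbonyl, which the weak heterodiene character of an ester and the reversible cyclobutenone opening (only the rotamer with the alkenyl arm turned toward the ketene can close to a benzene) should secure; light above 300 nm spares the benzoate chromophores, and the excess alkyne is stripped cold before heating so that it does not fragment to ketene.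

Step 12
Reactants: 26 4-(methoxycarbonyl)-3-methoxy-2,5,6-trimethylphenyl 2-tert-butoxy-4-hydroxy-5,6-dimethylbenzoate
Product: 27 4-(methoxycarbonyl)-3-methoxy-2,5,6-trimethylphenyl 2,4-dihydroxy-5,6-dimethylbenzoate
Conditions: CF3CO2H/CH2Cl2 (1:4), Et3SiH (3 equiv), 0 °C
Reagents that add atoms: none
Why: Acidolysis of the aryl tert-butyl ether releases the tert-butyl cation, which triethylsilane reduces before it can alkylate the open C5 of ring A, and the two esters should survive cold trifluoroacetic acid.

Step 13
Reactants: 27 4-(methoxycarbonyl)-3-methoxy-2,5,6-trimethylphenyl 2,4-dihydroxy-5,6-dimethylbenzoate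
Product: 29 4-(methoxycarbonyl)-3-methoxy-2,5,6-trimethylphenyl 3-formyl-2,4-dihydroxy-5,6-dimethylbenzoate, via chloro(methoxy)methyl arene 28 (not isolated)
Conditions: Cl2CHOCH3 (2 equiv), TiCl4 (4 equiv), CH2Cl2, −20 to 0 °C; then 1 M aq HCl
Reagents that add atoms: dichloromethyl methyl ether COC(Cl)Cl; water O
Why: Rieche formylation can only enter at C5 of ring A, the single unsubstituted aromatic carbon of the molecule, which is flanked by both phenolic oxygens, and hydrolysis on work-up should give the aldehyde of the target.

**Compound list**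

1 | methyl 2,4-dihydroxy-3,6-dimethylbenzoate | COC(=O)c1c(C)cc(O)c(C)c1O | starting material
2 | methyl 3-[chloro(methoxy)methyl]-4,6-dihydroxy-2,5-dimethylbenzoate (racemic, transient) | COC(=O)c1c(C)c(C(Cl)OC)c(O)c(C)c1O | intermediate
3 | methyl 3-formyl-4,6-dihydroxy-2,5-dimethylbenzoate | COC(=O)c1c(C)c(C=O)c(O)c(C)c1O | intermediate
4 | methyl 4,6-dihydroxy-3-(hydroxymethyl)-2,5-dimethylbenzoate (transient) | COC(=O)c1c(C)c(CO)c(O)c(C)c1O | intermediate
5 | methyl 2,4-dihydroxy-3,5,6-trimethylbenzoate | COC(=O)c1c(C)c(C)c(O)c(C)c1O | intermediate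
6 | methyl 4-(benzyloxy)-2-hydroxy-3,5,6-trimethylbenzoate | COC(=O)c1c(C)c(C)c(OCc2ccccc2)c(C)c1O | intermediate
7 | methyl 4-(benzyloxy)-2-methoxy-3,5,6-trimethylbenzoate | COC(=O)c1c(C)c(C)c(OCc2ccccc2)c(C)c1OC | intermediate
8 | methyl 4-hydroxy-2-methoxy-3,5,6-trimethylbenzoate | COC(=O)c1c(C)c(C)c(O)c(C)c1OC | intermediate
9 | (E)-2-methylbut-2-enoyl chloride | C/C=C(\C)C(=O)Cl | starting material
10 | 2,2-dimethyl-1,3-dioxane-4,6-dione | CC1(C)OC(=O)CC(=O)O1 | starting material
11 | 5-[(E)-1-hydroxy-2-methylbut-2-en-1-ylidene]-2,2-dimethyl-1,3-dioxane-4,6-dione | C/C=C(\C)C(O)=C1C(=O)OC(C)(C)OC1=O | intermediate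
12 | (E)-4-methylhexa-1,4-diene-1,3-dione (transient acylketene) | O=C=CC(=O)/C(C)=C/C | intermediate
13 | 4-(methoxycarbonyl)-3-methoxy-2,5,6-trimethylphenyl (E)-4-methyl-3-oxohex-4-enoate | COC(=O)c1c(C)c(C)c(OC(=O)CC(=O)/C(C)=C/C)c(C)c1OC | intermediate
14 | 4-(methoxycarbonyl)-3-methoxy-2,5,6-trimethylphenyl (E)-2-diazo-4-methyl-3-oxohex-4-enoate | COC(=O)c1c(C)c(C)c(OC(=O)C(=[N+]=[N-])C(=O)/C(C)=C/C)c(C)c1OC | intermediate
15 | trichloroethene | ClC=C(Cl)Cl | starting material
16 | potassium tert-butoxide | CC(C)(C)[O-].[K+] | starting material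
17 | dichloroethyne (transient) | ClC#CCl | intermediate
18 | (E)-1-tert-butoxy-1,2-dichloroethene | Cl/C=C(/Cl)OC(C)(C)C | intermediate
19 | 1-tert-butoxy-2-chloroethyne (transient) | CC(C)(C)OC#CCl | intermediate
20 | lithium tert-butoxyethynide (transient) | [Li]C#COC(C)(C)C | intermediate
21 | tert-butoxyethyne | C#COC(C)(C)C | intermediate
22 | 4-(methoxycarbonyl)-3-methoxy-2,5,6-trimethylphenyl (E)-3-methyl-2-(oxomethylidene)pent-3-enoate (transient vinylketene) | COC(=O)c1c(C)c(C)c(OC(=O)C(=C=O)/C(C)=C/C)c(C)c1OC | intermediate
23 | 4-(methoxycarbonyl)-3-methoxy-2,5,6-trimethylphenyl 2-tert-butoxy-1-[(E)-but-2-en-2-yl]-4-oxocyclobut-2-ene-1-carboxylate (racemic, transient) | COC(=O)c1c(C)c(C)c(OC(=O)C2(/C(C)=C/C)C(OC(C)(C)C)=CC2=O)c(C)c1OC | intermediate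
24 | 4-(methoxycarbonyl)-3-methoxy-2,5,6-trimethylphenyl (2Z)-3-tert-butoxy-2-[(E)-but-2-en-2-yl]-5-oxopenta-2,4-dienoate (transient dienylketene) | COC(=O)c1c(C)c(C)c(OC(=O)/C(=C(\OC(C)(C)C)C=C=O)/C(C)=C/C)c(C)c1OC | intermediate
25 | 4-(methoxycarbonyl)-3-methoxy-2,5,6-trimethylphenyl 6-tert-butoxy-2,3-dimethyl-4-oxocyclohexa-1,5-diene-1-carboxylate (racemic, transient) | COC(=O)c1c(C)c(C)c(OC(=O)C2=C(C)C(C)C(=O)C=C2OC(C)(C)C)c(C)c1OC | intermediate
26 | 4-(methoxycarbonyl)-3-methoxy-2,5,6-trimethylphenyl 2-tert-butoxy-4-hydroxy-5,6-dimethylbenzoate | COC(=O)c1c(C)c(C)c(OC(=O)c2c(C)c(C)c(O)cc2OC(C)(C)C)c(C)c1OC | intermediate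
27 | 4-(methoxycarbonyl)-3-methoxy-2,5,6-trimethylphenyl 2,4-dihydroxy-5,6-dimethylbenzoate | COC(=O)c1c(C)c(C)c(OC(=O)c2c(C)c(C)c(O)cc2O)c(C)c1OC | intermediate
28 | 4-(methoxycarbonyl)-3-methoxy-2,5,6-trimethylphenyl 3-[chloro(methoxy)methyl]-2,4-dihydroxy-5,6-dimethylbenzoate (racemic, transient) | COC(=O)c1c(C)c(C)c(OC(=O)c2c(C)c(C)c(O)c(C(Cl)OC)c2O)c(C)c1OC | intermediate
29 | 4-(methoxycarbonyl)-3-methoxy-2,5,6-trimethylphenyl 3-formyl-2,4-dihydroxy-5,6-dimethylbenzoate | COC(=O)c1c(C)c(C)c(OC(=O)c2c(C)c(C)c(O)c(C=O)c2O)c(C)c1OC | target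

**Step count and risks**

Total step count: 13. Longest linear sequence: 10 steps (steps 1, 2, 3, 4, 5, 7, 8, 11, 12, 13); step 6 and steps 9–10 are side branches.

Steps most likely to fail:

Step 11. What may go wrong:
- light-driven E/Z isomerization of the enone followed by a 1,5-hydrogen shift of the (Z)-vinylketene to a dienal;
- capture of the ester-substituted ketene by the ynol ether through the ester carbonyl instead of the C=C bond, or closure of the opened dienylketene onto the ester oxygen;
- fragmentation of the ynol ether to ketene and isobutene before it has added;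
- photo-Fries migration of the aryl ester.

Fallback, from 8 to 27: ring A would be made by aldol aromatization of a polyketide chain delivered to the phenol as an acylketene. Purchased 2,2,6-trimethyl-4H-1,3-dioxin-4-one is deprotonated at its 6-methyl group with LiN(SiMe3)2 in THF at −78 °C and C-acylated with propanoyl chloride to 2,2-dimethyl-6-(2-oxobutyl)-4H-1,3-dioxin-4-one F1. The dianion of F1 (LiN(iPr)2, THF, −78 °C) is acylated at its terminal carbon with N-methoxy-N-methylacetamide to 2,2-dimethyl-6-(3-methyl-2,4-dioxopentyl)-4H-1,3-dioxin-4-one F2. Heating F2 with 8 in toluene at 110 °C expels acetone, and the phenol traps the acylketene as 4-(methoxycarbonyl)-3-methoxy-2,5,6-trimethylphenyl 6-methyl-3,5,7-trioxooctanoate F3. Cs2CO3 in THF, then dilute HCl, should close the C1–C2 bond of ring A by intramolecular aldol condensation and dehydrate to the resorcinol 27, where the route is rejoined before step 13.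

Step 7. What may go wrong: slow addition of the hindered, electron-poor phenol to the alkenoyl ketene, so that the ketene dimerizes or the alkene drifts out of conjugation; the same fallback also covers a poor acylation in step 6.

Fallback, from 8 to 14: 8 is acylated with bromoacetyl bromide (pyridine, CH2Cl2, 0 °C) to 4-(methoxycarbonyl)-3-methoxy-2,5,6-trimethylphenyl 2-bromoacetate F4. With N,N'-bis(4-methylbenzenesulfonyl)hydrazine and DBU in THF at 0 °C, F4 should give 4-(methoxycarbonyl)-3-methoxy-2,5,6-trimethylphenyl 2-diazoacetate F5. DBU-catalysed aldol addition of F5 to (E)-2-methylbut-2-enal in MeCN gives racemic 4-(methoxycarbonyl)-3-methoxy-2,5,6-trimethylphenyl (E)-2-diazo-3-hydroxy-4-methylhex-4-enoate F6. Oxidation of the allylic alcohol with Dess–Martin periodinane (CH2Cl2, NaHCO3) gives 14, where the route is rejoined before step 11.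

Step 10. What may go wrong: loss of the volatile alkyne during isolation, or its retro-ene fragmentation to ketene and isobutene on concentration.

Fallback, from 18 to 27: the lithium acetylide 20, made from 18 as in step 10, is silylated in the flask with Me3SiCl instead of being protonated. This gives tert-butoxy(trimethylsilyl)ethyne F7, which is much less volatile and is handled as a cold solution. F7 takes the place of 21 in the irradiation with 14, the silicon-bearing carbon becoming C5, and should give 4-(methoxycarbonyl)-3-methoxy-2,5,6-trimethylphenyl 2-tert-butoxy-4-hydroxy-5,6-dimethyl-3-(trimethylsilyl)benzoate F8. The acid of step 12 (CF3CO2H, Et3SiH, CH2Cl2) then removes the tert-butyl group and, by ipso-protodesilylation at the doubly oxygen-flanked C5, the silyl group, so that the route is rejoined at 27.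

Further compounds
F1 | step 11 | 2,2-dimethyl-6-(2-oxobutyl)-4H-1,3-dioxin-4-one | CCC(=O)CC1=CC(=O)OC(C)(C)O1
F2 | step 11 | 2,2-dimethyl-6-(3-methyl-2,4-dioxopentyl)-4H-1,3-dioxin-4-one | CC(=O)C(C)C(=O)CC1=CC(=O)OC(C)(C)O1
F3 | step 11 | 4-(methoxycarbonyl)-3-methoxy-2,5,6-trimethylphenyl 6-methyl-3,5,7-trioxooctanoate | COC(=O)c1c(C)c(C)c(OC(=O)CC(=O)CC(=O)C(C)C(C)=O)c(C)c1OC
F4 | step 7 | 4-(methoxycarbonyl)-3-methoxy-2,5,6-trimethylphenyl 2-bromoacetate | COC(=O)c1c(C)c(C)c(OC(=O)CBr)c(C)c1OC
F5 | step 7 | 4-(methoxycarbonyl)-3-methoxy-2,5,6-trimethylphenyl 2-diazoacetate | COC(=O)c1c(C)c(C)c(OC(=O)C=[N+]=[N-])c(C)c1OC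
F6 | step 7 | 4-(methoxycarbonyl)-3-methoxy-2,5,6-trimethylphenyl (E)-2-diazo-3-hydroxy-4-methylhex-4-enoate (racemic) | COC(=O)c1c(C)c(C)c(OC(=O)C(=[N+]=[N-])C(O)/C(C)=C/C)c(C)c1OC
F7 | step 10 | tert-butoxy(trimethylsilyl)ethyne | CC(C)(C)OC#C[Si](C)(C)C
F8 | step 10 | 4-(methoxycarbonyl)-3-methoxy-2,5,6-trimethylphenyl 2-tert-butoxy-4-hydroxy-5,6-dimethyl-3-(trimethylsilyl)benzoate | COC(=O)c1c(C)c(C)c(OC(=O)c2c(C)c(C)c(O)c([Si](C)(C)C)c2OC(C)(C)C)c(C)c1OC
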